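**The flasks.** Free catalyst turns starting material into target in closed, stirred flasks at one temperature. Monday's flask and Tuesday's flask share a charge of starting material and differ in catalyst, and Thursday's flask has the same charge with less catalyst still.

| flask | starting material | free catalyst | time |
|---|---|---|---|
| Tuesday's | 100 mM | 8.00 mM |  |
| Friday's | 40.0 mM | 8.00 mM |  |
| Monday's | 100 mM | 4.00 mM |  |
| Wednesday's | 150 mM | 8.00 mM |  |
| Thursday's | 100 mM | 2.30 mM | 40 min |

- Tuesday's run (time / min: [target] / mM): 5.7: 25.8; 11: 44.8; 17: 61.1; 23: 72.6; 29: 80.6; 34: 85.8; 40: 89.2
- Friday's run (time / min: [target] / mM): 5.7: 11.7; 11: 19.3; 17: 24.9; 23: 28.7; 29: 31.7; 34: 33.1; 40: 34.8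
- Monday's run (time / min: [target] / mM): 5.7: 14.6; 11: 27.6; 17: 39.7; 23: 50.4; 29: 59.6; 34: 66.5; 40: 72.4
- Wednesday's run (time / min: [target] / mM): 5.7: 34.1; 11: 61.9; 17: 86.2; 23: 104.7; 29: 117.7; 34: 126.0; 40: 132.7

(each reading ± 0.3 mM)

* order of the initial rate in [free catalyst], near the charge of the Tuesday's run, the rate being that where two percent of its starting material are target
* order of the initial rate in [starting material], near the charge of the Tuesday's run, the rate being that where two percent of its starting material are target (one fixed amount of target, the same in the runs compared)
* the Friday's run starts with 60.0 mM less of starting material than the Tuesday's run, and with no target. Compared where both hold the same amount of starting material, once fifteen percent of what the Friday's run was charged with has turned into target, is the Friday's run faster, slower or alike (within a tenth)?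
* target in the Thursday's run at 40 min, as a share of the starting material charged

- Overall: starting material -> target, with free catalyst as catalyst.
- Constant volume, constant temperature.
- Bound and free are read together.
- An order is taken over about fifteen percent of the charge, up and down.

**First way.** The scale starts from independent catalyst units, where half the c(free catalyst) takes twice the time to one amount of target. Tuesday's flask holds 72.6 mM at 23 min, and Monday's flask, with half the catalyst, holds 72.4 mM at 40 min. That is sooner than the 46.0 min of the independent case. The logarithm of the time ratio over the logarithm of the catalyst ratio is 0.798. This exponent, by which the time to one amount of target stretches as catalyst is cut at equal charge of starting material, is the clock order.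

**Second way.** The first readings of the same two flasks, both at 5.7 min, stand in a ratio that gives an order of 0.821. The scatter of those two readings moves this order by about 0.0341, and the two ways differ by 0.0230. Both ways rest on the same two flasks, at 4.00 mM and 8.00 mM, so this agreement says nothing about the 2.30 mM of Thursday's flask, which lies lower.

**Own reckoning.** Thursday's flask has the charge of starting material of Monday's flask, and if the clock order is taken as steady below 4.00 mM, its catalyst stretches the clock by 1.56. On that assumption its 40 min match 25.7 min in Monday's flask. Between Monday's readings that gives 54.6 mM of target, a share of 54.6 %.

**The forecast.** The forecast gives an order in catalyst of 0.88 (0.78 to 0.98), an order in starting material of 0.72 (0.6 to 0.85), and alike for Friday's flask against Tuesday's flask. For Thursday's flask it gives 52 % (47 % to 56 %), “assuming no new behaviour at low catalyst”. That share is lower than the reckoning above.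

**The result.** Thursday's flask gives 52.5 %, with orders of 0.84 in catalyst and 0.73 in starting material, and Friday's flask comes out alike, at a rate ratio of 1.0.

    free catalyst + starting material ⇌ catalyst-substrate complex, settled at all times (138.0 M⁻¹)
    catalyst-substrate complex + starting material ⇌ doubly bound catalyst, settled at all times (22.90 M⁻¹)
    doubly bound catalyst → target + catalyst-substrate complex (3.006 min⁻¹)
    2 free catalyst ⇌ resting dimer, settled at all times (250.0 M⁻¹)
    2 starting material ⇌ idle substrate dimer, settled at all times (101.0 M⁻¹)

The reckoning of 54.6 % stands above the flask, as does a power law over the runs, with best order 0.77 in catalyst, at 55.4 % for Thursday's flask. The clock order stretches Monday's time to half of the charge, 22.7 min, to 35.4 min in Thursday's flask, which lies before 40 min, as a share above half requires. Shrunk by the same rule, Monday's time gives 13.1 min for Tuesday's flask, whose simulated time is 12.7 min.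

The runs come from a simulation on assumed constants.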